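**Retrosynthetic overview**
1. Target ⇐ Steglich acylation of O6 and hydroxyl-directed epoxidation of a trans-fused hydroazulene diol monoacetate; the oxirane is the last ring made.
2. Ring B (seven-membered, formed second) ⇐ ring-closing metathesis of a C1 allyl arm and a C6 2-methylallyl carbinol, the latter from Brown methallylation of a cyclopentane carbaldehyde.
3. Ring A (cyclopentane, formed first) ⇐ intramolecular aldol C5→C4 of a 1,6-keto aldehyde, which creates the C4 isopropyl carbinol.
4. Key bond C1–C2 ⇐ homoaldol addition of an α-titanated (Z)-allyl carbamate (a homoenolate equivalent of the C6 aldehyde, nucleophilic at C1) to a β-ketal aldehyde; this gives the quaternary C1, the C2 carbinol and the masked C6 aldehyde in one step.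
5. Fragments ⇐ but-2-yn-1-ol plus an allyl unit, and ethyl 4-methyl-3-oxopentanoate.

Assumption (locants): carbons are labelled as in daucane – C1 methyl-bearing ring-fusion carbon, C2 acetoxy carbon, C3 CH2, C4 isopropyl carbinol, C5 ring-fusion CH, C6 aroyloxy carbon, C7 CH2, C8 (methyl) and C9 oxirane carbons, C10 CH2; on this numbering the target is 1S,2S,4S,5R,6S,8R,9S.

**Route**

Step 1
Reactants: 1 but-2-yn-1-ol
Product: 3 (2Z)-3-iodobut-2-en-1-ol, via cyclic alkenylaluminate 2 (not isolated)
Conditions: NaAlH2(OCH2CH2OCH3)2, Et2O, 0 °C; then iodine, THF, −78 to 0 °C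
Reagents that add atoms: iodine, [I][I]
Why: Hydroxyl-directed trans-hydroalumination of the propargylic alcohol puts aluminium on C3 inside a five-membered alkoxyaluminate, and iodinolysis of the C–Al bond with retention gives the Z-iodide (iodine cis to CH2OH), which fixes the later olefin geometry.

Step 2
Reactants: 3 (2Z)-3-iodobut-2-en-1-ol
Product: 4 (2Z)-3-methylhexa-2,5-dien-1-ol
Conditions: allylSnBu3, PdCl2(MeCN)2 (5 mol %), DMF, 25 °C
Reagents that add atoms: allyltributylstannane, C=CC[Sn](CCCC)(CCCC)CCCC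
Why: Stille cross-coupling of an alkenyl iodide goes with retention of double-bond geometry, so the allyl group ends cis to CH2OH (2Z).

Step 3
Reactants: 4 (2Z)-3-methylhexa-2,5-dien-1-ol
Product: 6 (2Z)-3-methylhexa-2,5-dien-1-yl N,N-diisopropylcarbamate, via sodium alkoxide 5 (not isolated)
Conditions: NaH, THF, 0 °C; then i-Pr2NCOCl, reflux
Reagents that add atoms: N,N-diisopropylcarbamoyl chloride, CC(C)N(C(C)C)C(=O)Cl
Why: O-Carbamoylation of the alkoxide (nucleophilic acyl substitution) installs the hindered carbamate that later directs α-lithiation and resists attack by alkyllithium.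

Step 4
Reactants: 7 ethyl 4-methyl-3-oxopentanoate
Product: 8 ethyl 2-[2-(propan-2-yl)-1,3-dioxolan-2-yl]acetate
Conditions: HOCH2CH2OH, p-TsOH (cat.), toluene, reflux, Dean–Stark
Reagents that add atoms: ethylene glycol, OCCO
Why: Acid-catalysed ketalisation with azeotropic removal of water masks the ketone so that the later aldehyde is not a free β-dicarbonyl.

Step 5
Reactants: 8 ethyl 2-[2-(propan-2-yl)-1,3-dioxolan-2-yl]acetate
Product: 9 2-[2-(propan-2-yl)-1,3-dioxolan-2-yl]acetaldehyde
Conditions: i-Bu2AlH, CH2Cl2, −78 °C; aq. potassium sodium tartrate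
Reagents that add atoms: none
Why: Partial ester reduction by i-Bu2AlH at −78 °C stops at the tetrahedral aluminium hemiacetal, which gives the aldehyde on work-up.

Step 6
Reactants: 6 (2Z)-3-methylhexa-2,5-dien-1-yl N,N-diisopropylcarbamate; 9 2-[2-(propan-2-yl)-1,3-dioxolan-2-yl]acetaldehyde
Product: 12 (1Z,3S,4S)-4-hydroxy-3-methyl-5-[2-(propan-2-yl)-1,3-dioxolan-2-yl]-3-(prop-2-en-1-yl)pent-1-en-1-yl N,N-diisopropylcarbamate, via lithio carbamate 10 (not isolated), via allyltitanium 11 (not isolated)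
Conditions: s-BuLi, (+)-sparteine, toluene, −78 °C; Ti(Oi-Pr)4, −78 °C; then 9, −78 to −40 °C; aq. NH4Cl
Reagents that add atoms: none
Why: Hoppe homoaldol reaction: sparteine-controlled removal of the pro-R α-proton gives the (R)-lithio carbamate, lithium–titanium exchange with inversion gives an α-titanated allyl carbamate that acts as a homoenolate equivalent and adds through its γ-carbon (C1) to the aldehyde in a closed chair transition state (aldehyde residue equatorial, carbamoyloxy group axial), so the Z-olefin geometry and the titanium-bearing centre set the quaternary C1 (S) and the C2 carbinol (S, methyl anti to OH) and leave the C6 aldehyde masked as a Z-enol carbamate.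

Step 7
Reactants: 12 (homoaldol adduct)
Product: 13 (1Z,3S,4S)-4-acetoxy-3-methyl-5-[2-(propan-2-yl)-1,3-dioxolan-2-yl]-3-(prop-2-en-1-yl)pent-1-en-1-yl N,N-diisopropylcarbamate
Conditions: Ac2O, DMAP (cat.), pyridine, CH2Cl2, 25 °C
Reagents that add atoms: acetic anhydride, CC(=O)OC(C)=O
Why: DMAP-catalysed acylation of the neopentyl secondary alcohol puts the acetate on O2 before any other hydroxyl exists, without touching a stereocentre.

Step 8
Reactants: 13 (acetate)
Product: 14 (3S,4S)-3,7-dimethyl-1,6-dioxo-3-(prop-2-en-1-yl)octan-4-yl acetate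
Conditions: Hg(OAc)2 (5 mol %), CH3SO3H, THF–H2O, 25 °C
Reagents that add atoms: water, O
Why: Mercury-catalysed acid hydrolysis of the enol carbamate (Hoppe decarbamoylation) and acid hydrolysis of the dioxolane release the C6 aldehyde and the C4 ketone while the acetate and both stereocentres are untouched.

Step 9
Reactants: 14 (keto aldehyde)
Product: 15 (1S,2S,3S,4S)-3-formyl-4-hydroxy-2-methyl-4-(propan-2-yl)-2-(prop-2-en-1-yl)cyclopentyl acetate
Conditions: (S)-proline (30 mol %), DMSO, 25 °C
Reagents that add atoms: none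
Why: Proline-catalysed intramolecular aldol addition (5-enolexo enamine aldol) of the aldehyde to the ketone closes ring A; the isopropyl group turns to the ring face opposite the C1 methyl and C2 acetoxy groups, so the tertiary hydroxyl forms cis to the acetate (4S), and the epimerisable formyl-bearing C5 settles with the formyl group trans to isopropyl.

Step 10
Reactants: 15 (cyclopentane carbaldehyde)
Product: 17 (1S,2S,3R,4S)-4-hydroxy-3-[(1S)-1-hydroxy-3-methylbut-3-en-1-yl]-2-methyl-4-(propan-2-yl)-2-(prop-2-en-1-yl)cyclopentyl acetate, via borinate ester 16 (not isolated)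
Conditions: (−)-Ipc2B(CH2C(CH3)=CH2), Et2O, −78 °C; then HOCH2CH2NH2, 25 °C
Reagents that add atoms: (−)-B-(2-methylallyl)diisopinocampheylborane, CC(=C)CB([C@@H]1C[C@@H]2C[C@H]([C@H]1C)C2(C)C)[C@@H]1C[C@@H]2C[C@H]([C@H]1C)C2(C)C
Why: Brown asymmetric allylboration: the reagent from (+)-α-pinene adds the 2-methylallyl group to the Si face of the aldehyde through a chair transition state, which gives the 6S carbinol under reagent control, and the ethanolamine work-up spares the acetate.

Step 11
Reactants: 17 (diene diol)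
Product: 18 (1S,2S,4S,5R,6S)-4,6-dihydroxydauc-8-en-2-yl acetate
Conditions: second-generation Grubbs catalyst RuCl2(=CHPh)(PCy3)(H2IMes) (5 mol %), CH2Cl2 (2 mM), 40 °C
Reagents that add atoms: none
Why: Ring-closing metathesis of the allyl and 2-methylallyl arms, which are trans on the cyclopentane, forms the trisubstituted C8=C9 olefin and the trans-fused seven-membered ring B without touching a stereocentre.

Step 12
Reactants: 18 (hydroazulene diol)
Product: 19 (1S,2S,4S,5R,6S,8R,9S)-8,9-epoxy-4,6-dihydroxydaucan-2-yl acetate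
Conditions: VO(acac)2 (5 mol %), t-BuOOH, CH2Cl2, 0 to 25 °C
Reagents that add atoms: tert-butyl hydroperoxide, CC(C)(C)OO
Why: Vanadium-catalysed hydroxyl-directed epoxidation: the homoallylic C6 hydroxyl binds the peroxo-vanadium species and delivers oxygen to the olefin face it occupies, which gives the 8R,9S oxirane syn to O6.

Step 13
Reactants: 19 (epoxy diol)
Product: 20 (1S,2S,4S,5R,6S,8R,9S)-2-acetoxy-8,9-epoxy-4-hydroxydaucan-6-yl 3,4-dimethoxybenzoate
Conditions: 3,4-(MeO)2C6H3CO2H, DCC, DMAP, CH2Cl2, 25 °C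
Reagents that add atoms: 3,4-dimethoxybenzoic acid, COc1ccc(C(=O)O)cc1OC
Why: Steglich esterification acylates the only secondary hydroxyl (O6) while the tertiary C4 hydroxyl is too hindered to react and the oxirane and acetate are inert to the conditions.

**Compound list**
1 | but-2-yn-1-ol | CC#CCO | starting material
2 | sodium 2,2-bis(2-methoxyethoxy)-3-methyl-2,5-dihydro-1,2-oxaluminol-2-uide (cyclic Z-alkenylaluminate) | CC1=CCO[Al-]1(OCCOC)OCCOC.[Na+] | intermediate
3 | (2Z)-3-iodobut-2-en-1-ol | C/C(I)=C/CO | intermediate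
4 | (2Z)-3-methylhexa-2,5-dien-1-ol | C=CC/C(C)=C\CO | intermediate
5 | sodium (2Z)-3-methylhexa-2,5-dien-1-olate | C=CC/C(C)=C\C[O-].[Na+] | intermediate
6 | (2Z)-3-methylhexa-2,5-dien-1-yl N,N-diisopropylcarbamate | C=CC/C(C)=C\COC(=O)N(C(C)C)C(C)C | intermediate
7 | ethyl 4-methyl-3-oxopentanoate | CCOC(=O)CC(=O)C(C)C | starting material
8 | ethyl 2-[2-(propan-2-yl)-1,3-dioxolan-2-yl]acetate | CCOC(=O)CC1(C(C)C)OCCO1 | intermediate
9 | 2-[2-(propan-2-yl)-1,3-dioxolan-2-yl]acetaldehyde | O=CCC1(C(C)C)OCCO1 | intermediate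
10 | (1R,2Z)-1-lithio-3-methylhexa-2,5-dien-1-yl N,N-diisopropylcarbamate (as its (+)-sparteine complex) | [Li][C@@H](OC(=O)N(C(C)C)C(C)C)/C=C(/C)CC=C | intermediate
11 | (1S,2Z)-3-methyl-1-[tri(propan-2-yloxy)titanio]hexa-2,5-dien-1-yl N,N-diisopropylcarbamate | CC(C)O[Ti](OC(C)C)(OC(C)C)[C@H](OC(=O)N(C(C)C)C(C)C)/C=C(/C)CC=C | intermediate
12 | (1Z,3S,4S)-4-hydroxy-3-methyl-5-[2-(propan-2-yl)-1,3-dioxolan-2-yl]-3-(prop-2-en-1-yl)pent-1-en-1-yl N,N-diisopropylcarbamate | C=CC[C@@](C)(/C=C\OC(=O)N(C(C)C)C(C)C)[C@@H](O)CC1(C(C)C)OCCO1 | intermediate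
13 | (1Z,3S,4S)-4-acetoxy-3-methyl-5-[2-(propan-2-yl)-1,3-dioxolan-2-yl]-3-(prop-2-en-1-yl)pent-1-en-1-yl N,N-diisopropylcarbamate | C=CC[C@@](C)(/C=C\OC(=O)N(C(C)C)C(C)C)[C@@H](OC(C)=O)CC1(C(C)C)OCCO1 | intermediate
14 | (3S,4S)-3,7-dimethyl-1,6-dioxo-3-(prop-2-en-1-yl)octan-4-yl acetate | C=CC[C@@](C)(CC=O)[C@@H](OC(C)=O)CC(=O)C(C)C | intermediate
15 | (1S,2S,3S,4S)-3-formyl-4-hydroxy-2-methyl-4-(propan-2-yl)-2-(prop-2-en-1-yl)cyclopentyl acetate (OAc, OH, CHO and 2-methyl all cis; allyl and isopropyl on the other face) | C=CC[C@]1(C)[C@@H](OC(C)=O)C[C@](O)(C(C)C)[C@H]1C=O | intermediate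
16 | diisopinocampheylborinate ester of 17 at the side-chain (C6) oxygen | C=CC[C@]1(C)[C@@H](OC(C)=O)C[C@](O)(C(C)C)[C@H]1[C@@H](OB([C@@H]2C[C@@H]3C[C@H]([C@H]2C)C3(C)C)[C@@H]2C[C@@H]3C[C@H]([C@H]2C)C3(C)C)CC(C)=C | intermediate
17 | (1S,2S,3R,4S)-4-hydroxy-3-[(1S)-1-hydroxy-3-methylbut-3-en-1-yl]-2-methyl-4-(propan-2-yl)-2-(prop-2-en-1-yl)cyclopentyl acetate | C=CC[C@]1(C)[C@@H](OC(C)=O)C[C@](O)(C(C)C)[C@H]1[C@@H](O)CC(C)=C | intermediate
18 | (1S,2S,4S,5R,6S)-4,6-dihydroxydauc-8-en-2-yl acetate (trans-fused; 2-OAc, 4-OH, 6-OH and C1 methyl on one face) | O[C@H]1CC(C)=CC[C@]2(C)[C@@H](OC(C)=O)C[C@](O)(C(C)C)[C@@H]12 | intermediate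
19 | (1S,2S,4S,5R,6S,8R,9S)-8,9-epoxy-4,6-dihydroxydaucan-2-yl acetate | O[C@H]1C[C@@]3(C)O[C@H]3C[C@]2(C)[C@@H](OC(C)=O)C[C@](O)(C(C)C)[C@@H]12 | intermediate
20 | (1S,2S,4S,5R,6S,8R,9S)-2-acetoxy-8,9-epoxy-4-hydroxydaucan-6-yl 3,4-dimethoxybenzoate (CNP0330776.1) | COc1ccc(C(=O)O[C@H]2C[C@@]3(C)O[C@H]3C[C@]3(C)[C@@H](OC(C)=O)C[C@](O)(C(C)C)[C@@H]23)cc1OC | target

**Step count**
Total steps: 13 (three to carbamate 6, two to aldehyde 9, eight after their union).
Longest linear sequence: 11 steps (steps 1–3 and 6–13).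

**Three steps most likely to fail, each with a fallback**

Step 6 (homoaldol). The lithiation may be poorly enantioselective for this γ,γ-disubstituted allyl carbamate, the bis-allylic CH2 may compete for the base, and the quaternary centre must form at the hindered γ-carbon. The fallback sets out from 6 and 9 and comes back at 12. The two partners are coupled without a chiral ligand (n-BuLi, TMEDA, then Ti(Oi-Pr)4); the chair transition state still fixes the relative configuration, so 12 forms together with its mirror image, the enantiomeric homoaldol adduct F1. The mixture is esterified with (S)-2-methoxy-2-phenylacetic acid (DCC, DMAP) to give the O-methylmandelate ester of 12 F2 and the O-methylmandelate ester of the antipode F3, which are separated by chromatography. Methanolysis of F2 (K2CO3, MeOH) returns 12.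

Step 9 (aldol ring closure). The hindered isopropyl ketone may react slowly, the β-acetoxy ketone may eliminate, and the C4 configuration rests on a steric argument only. The fallback sets out from 12 and comes back at 15. The free alcohol 12 is unmasked (Hg(OAc)2 cat., CH3SO3H, aqueous THF) to the hydroxy keto aldehyde F4, which rests as its five-membered lactol. It is cyclised under magnesium templating (MgBr2·OEt2, Et3N, CH2Cl2): the metal bridges the C2 alkoxide and the C4 ketone and so forces the new tertiary oxygen cis to O2, giving the diol aldehyde F5. Selective acetylation of its secondary hydroxyl (Ac2O, pyridine, 0 °C) rejoins the route at 15.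

Step 10 (methallylation). Reagent control must override the bias of a hindered α-branched β-hydroxy aldehyde, and a chelate model predicts that this bias favours the wrong C6 epimer. The fallback sets out from 15 and comes back at 17. An unselective Barbier addition (3-bromo-2-methylprop-1-ene, indium powder, aqueous THF) gives 17 mixed with the C6-epimeric diol F6. Dess–Martin oxidation converges both on the β-hydroxy ketone F7. Chelation-controlled syn reduction (Et2BOMe, NaBH4, THF–MeOH, −78 °C) then delivers external hydride to the exposed face of the O4/O6 boron chelate, which by the same chelate model gives the 6S alcohol 17.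

**Further compounds**
F1 | step 6 | (1Z,3R,4R)-4-hydroxy-3-methyl-5-[2-(propan-2-yl)-1,3-dioxolan-2-yl]-3-(prop-2-en-1-yl)pent-1-en-1-yl N,N-diisopropylcarbamate (enantiomer of 12) | C=CC[C@](C)(/C=C\OC(=O)N(C(C)C)C(C)C)[C@H](O)CC1(C(C)C)OCCO1
F2 | step 6 | (2S)-2-methoxy-2-phenylacetate ester of 12 at O2 | C=CC[C@@](C)(/C=C\OC(=O)N(C(C)C)C(C)C)[C@@H](OC(=O)[C@@H](OC)c1ccccc1)CC1(C(C)C)OCCO1
F3 | step 6 | (2S)-2-methoxy-2-phenylacetate ester of F1 at O2 | C=CC[C@](C)(/C=C\OC(=O)N(C(C)C)C(C)C)[C@H](OC(=O)[C@@H](OC)c1ccccc1)CC1(C(C)C)OCCO1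
F4 | step 9 | (3S,4S)-4-hydroxy-3,7-dimethyl-6-oxo-3-(prop-2-en-1-yl)octanal (open form of the lactol) | C=CC[C@@](C)(CC=O)[C@@H](O)CC(=O)C(C)C
F5 | step 9 | (1S,2S,3S,5S)-3,5-dihydroxy-2-methyl-5-(propan-2-yl)-2-(prop-2-en-1-yl)cyclopentane-1-carbaldehyde | C=CC[C@]1(C)[C@@H](O)C[C@](O)(C(C)C)[C@H]1C=O
F6 | step 10 | (1S,2S,3R,4S)-4-hydroxy-3-[(1R)-1-hydroxy-3-methylbut-3-en-1-yl]-2-methyl-4-(propan-2-yl)-2-(prop-2-en-1-yl)cyclopentyl acetate | C=CC[C@]1(C)[C@@H](OC(C)=O)C[C@](O)(C(C)C)[C@H]1[C@H](O)CC(C)=C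
F7 | step 10 | (1S,2S,3S,4S)-4-hydroxy-2-methyl-3-(3-methylbut-3-enoyl)-4-(propan-2-yl)-2-(prop-2-en-1-yl)cyclopentyl acetate | C=CC[C@]1(C)[C@@H](OC(C)=O)C[C@](O)(C(C)C)[C@H]1C(=O)CC(C)=C
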